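The route rests on the C-6(OR)–C-5H2–C-4(CH3)(O) triad (germacrane locants), which lies in the ten-membered carbocycle and in the oxepane ring of the 4,9-ether bridge. Read backwards, it is the product of a Prins addition of an isopropenyl group to an aldehyde, ended by capture of the C-4 cation by the C-9 hydroxyl. This one operation makes the C-5–C-6 and O–C-4 bonds, closes the carbocycle and both seven-membered ether rings, and sets C-4 and C-6. Its precursor is an open-chain γ-butyrolactone that bears a formyl group, an allylic alcohol and a remote 1,1-disubstituted alkene; it comes from a chiral butenolide in six steps.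

Key step: step 9

Remark (locants): germacrane numbering is used throughout: lactone C-12(=O)–O–C-8, acyloxy group on C-6, ether oxygen bridging C-4 and C-9, C-1=C-10 with CO2Me (C-14) on C-10, methyl C-15 on C-4, exocyclic methylene C-11=C-13.

Remark (side chain): the ester is read from the structure as (2S,3R)-2,3-dimethyloxirane-2-carboxylate, the cis-dimethyl epoxide that derives from (E)-2-methylbut-2-en-1-ol.

Step 1
Reactants: 1 (S)-5-(hydroxymethyl)furan-2(5H)-one
Product: 2 (S)-5-{[(tert-butyldimethylsilyl)oxy]methyl}furan-2(5H)-one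
Conditions: TBSCl, imidazole, DMF, 0 °C → rt
Reagents that add atoms: tert-butyldimethylsilyl chloride, CC(C)(C)[Si](C)(C)Cl
Why: Imidazole-promoted silylation of the primary alcohol leaves the future C-8 stereocentre (S) untouched and provides the bulky group that shields one face of the butenolide in the next step.

Step 2
Reactants: 2 (S)-5-{[(tert-butyldimethylsilyl)oxy]methyl}furan-2(5H)-one
Product: 3 (4S,5S)-5-{[(tert-butyldimethylsilyl)oxy]methyl}-4-(1,3-dioxolan-2-yl)oxolan-2-one (trans)
Conditions: 1,3-dioxolane (solvent), benzophenone (cat.), hν (350 nm, Pyrex), 10 °C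
Reagents that add atoms: 1,3-dioxolane, C1COCO1
Why: Benzophenone-sensitised hydrogen abstraction gives the nucleophilic 1,3-dioxolan-2-yl radical, which adds to the β-carbon of the butenolide anti to the silyloxymethyl group (photochemical radical conjugate addition), so that C-7 is set trans to C-8 and C-6 arrives as a protected aldehyde.

Step 3
Reactants: 3 (4S,5S)-5-{[(tert-butyldimethylsilyl)oxy]methyl}-4-(1,3-dioxolan-2-yl)oxolan-2-one
Product: 4 (4S,5S)-4-(1,3-dioxolan-2-yl)-5-(hydroxymethyl)oxolan-2-one
Conditions: HF·pyridine, THF, 0 °C → rt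
Reagents that add atoms: none
Why: Fluoride cleaves the primary silyl ether (desilylation) under mildly acidic conditions that spare the dioxolane and the lactone.

Step 4
Reactants: 4 (4S,5S)-4-(1,3-dioxolan-2-yl)-5-(hydroxymethyl)oxolan-2-one
Product: 5 (2S,3S)-3-(1,3-dioxolan-2-yl)-5-oxooxolane-2-carbaldehyde
Conditions: Dess–Martin periodinane, CH2Cl2, 0 °C → rt
Reagents that add atoms: none
Why: Dess–Martin oxidation is mild enough to give the α-oxygenated aldehyde (the future C-9) without epimerisation at C-8, provided the crude product is used at once.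

Step 5
Reactants: 6 4-methylpent-4-en-1-ol
Product: 7 4-methylpent-4-enal
Conditions: TEMPO (cat.), PhI(OAc)2, CH2Cl2, rt
Reagents that add atoms: none
Why: The oxoammonium cycle of the TEMPO oxidation converts the primary alcohol into the aldehyde and does not touch the 1,1-disubstituted alkene.

Step 6
Reactants: 7 4-methylpent-4-enal
Product: 8 methyl (2Z)-2-iodo-6-methylhepta-2,6-dienoate
Conditions: Ph3P=CHCO2Me, N-iodosuccinimide, CH2Cl2, −20 °C; then 7, −20 °C → rt
Reagents that add atoms: methyl (triphenylphosphoranylidene)acetate, COC(=O)C=P(c1ccccc1)(c1ccccc1)c1ccccc1; N-iodosuccinimide, O=C1CCC(=O)N1I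
Why: Iodination of the stabilised ylide and Wittig olefination in one flask place the ester trans to the chain, so that iodine and chain are cis (Z), the geometry that the cis ring alkene C-1=C-10 needs.

Step 7
Reactants: 5 (2S,3S)-3-(1,3-dioxolan-2-yl)-5-oxooxolane-2-carbaldehyde; 8 methyl (2Z)-2-iodo-6-methylhepta-2,6-dienoate
Product: 9 methyl (2E)-2-{(R)-[(2S,3S)-3-(1,3-dioxolan-2-yl)-5-oxooxolan-2-yl](hydroxy)methyl}-6-methylhepta-2,6-dienoate
Conditions: CrCl2, NiCl2 (cat.), DMSO, rt
Reagents that add atoms: none
Why: The Nozaki–Hiyama–Kishi coupling (Ni-catalysed oxidative addition, transmetalation to chromium, carbonyl addition) keeps the alkene geometry and tolerates lactone, ester and acetal, and Felkin–Anh addition anti to the lactone C–O bond should set C-9 as R (8,9-anti).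

Step 8
Reactants: 9 methyl (2E)-2-{(R)-[(2S,3S)-3-(1,3-dioxolan-2-yl)-5-oxooxolan-2-yl](hydroxy)methyl}-6-methylhepta-2,6-dienoate
Product: 10 methyl (2E)-2-{(R)-[(2S,3S)-3-formyl-5-oxooxolan-2-yl](hydroxy)methyl}-6-methylhepta-2,6-dienoate
Conditions: TsOH·H2O (cat.), acetone/H2O, rt
Reagents that add atoms: water, O
Why: Acid-catalysed transacetalisation and hydrolysis free the aldehyde under conditions too mild to hydrate the isopropenyl group, and the trans arrangement on the lactone disfavours lactol formation with the C-9 hydroxyl.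

Step 9
Reactants: 10 methyl (2E)-2-{(R)-[(2S,3S)-3-formyl-5-oxooxolan-2-yl](hydroxy)methyl}-6-methylhepta-2,6-dienoate
Product: 11 tricyclic hydroxy lactone (4S,6R,7R,8S,9R): the target skeleton with free C-6 hydroxyl and CH2 at C-11
Conditions: Me2AlCl (3 equiv), CH2Cl2 (0.002 M, slow addition of 10), −78 → −20 °C
Reagents that add atoms: none
Why: Proposed new method: Me2AlCl turns the C-9 hydroxyl into an aluminium alkoxide (methane leaves, so no protic acid can add to the isopropenyl group) and a further equivalent activates the aldehyde, whose carbon is attacked by the CH2 terminus of the 1,1-disubstituted alkene while the tertiary cationic centre developing at C-4 is captured across the ring by the alkoxide oxygen. The closest known reaction types are the Lewis-acid Prins and type 2 carbonyl-ene cyclisations that end by capture of the cation by a tethered hydroxyl and the cation–olefin macrocyclisations of acid chlorides used for fourteen-membered terpenoid rings, but a ten-membered carbocycle has not been closed in this way. The carbocycle closes in the 10-membered mode (exo at the carbonyl, endo at the olefin), and the ether closure is a transannular 1,6-capture at the cationic carbon that divides the carbocycle into the seven-membered oxepane and oxepene rings. C-6 is set at C–C bond formation: the need to keep the C-9 alkoxide within reach of C-4 holds the C-8–C-7–C-6–C-5 torsion gauche, so the alkene approaches anti to C-11 with the chelated carbonyl oxygen next to C-8 (Felkin–Anh type, 6R), and C-4 is dictated by C-9 because the one-atom oxygen bridge can only span the ring in a cis sense (4S). The step needs chemoselectivity for the electron-rich isopropenyl group over the ester-deactivated C-1=C-10 alkene, Markovnikov attack through the CH2 terminus, and ring closure over oligomerisation; these rest on the nucleophilicity gap between the two alkenes, on the tertiary cation, and on the folding imposed by the cis C-1=C-10 alkene and the trans-substituted lactone at high dilution.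

Step 10
Reactants: 12 (E)-2-methylbut-2-en-1-ol
Product: 13 [(2R,3R)-2,3-dimethyloxiran-2-yl]methanol
Conditions: tBuOOH, Ti(OiPr)4 (cat.), D-(−)-diethyl tartrate (cat.), 4 Å MS, CH2Cl2, −20 °C
Reagents that add atoms: tert-butyl hydroperoxide, CC(C)(C)OO
Why: Sharpless asymmetric epoxidation with D-(−)-diethyl tartrate delivers oxygen to the face of the (E)-allylic alcohol that gives the (2R,3R)-epoxy alcohol with cis methyl groups.

Step 11
Reactants: 13 [(2R,3R)-2,3-dimethyloxiran-2-yl]methanol
Product: 14 (2S,3R)-2,3-dimethyloxirane-2-carboxylic acid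
Conditions: RuCl3·xH2O (cat.), NaIO4, EtOAc/MeCN/H2O, rt
Reagents that add atoms: water, O
Why: Catalytic RuO4 generated from RuCl3 and NaIO4 oxidises the primary alcohol to the acid without opening the epoxide, and the C-2 descriptor changes to S only because the substituent priorities change.

Step 12
Reactants: 11 tricyclic hydroxy lactone; 14 (2S,3R)-2,3-dimethyloxirane-2-carboxylic acid
Product: 16 C-6 epoxy ester of 11 (saturated lactone; the target lacking the C-13 methylene), via mixed anhydride 15 (not isolated)
Conditions: 2,4,6-trichlorobenzoyl chloride, Et3N, THF, rt; then 11, DMAP (cat.), toluene, rt → 40 °C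
Reagents that add atoms: none
Why: Yamaguchi esterification activates the hindered α-quaternary acid as a mixed anhydride that DMAP attacks at the aliphatic carbonyl, so the ester should form with retention at C-6 and without risk to the epoxide stereocentres, which carry no α-hydrogen.

Step 13
Reactants: 16 C-6 epoxy ester (saturated lactone)
Product: 17 C-11 dimethylaminomethyl lactone (Mannich base; C-11 epimers)
Conditions: LiN(iPr)2, THF, −78 °C; then Eschenmoser's salt, −78 °C → rt
Reagents that add atoms: N,N-dimethylmethyleneiminium iodide (Eschenmoser's salt), C=[N+](C)C.[I-]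
Why: Kinetic deprotonation finds the lactone α-CH2 as the only simple α-position (the epoxy ester has no α-hydrogen and the enoate only vinylogous ones), and the enolate is trapped by the iminium salt in a Mannich reaction whose new C-11 centre is lost in the next step.

Step 14
Reactants: 17 C-11 dimethylaminomethyl lactone
Product: 19 target CNP0240298.1, via trimethylammonium iodide 18 (not isolated)
Conditions: MeI, MeOH, rt; then NaHCO3 (aq.), EtOAc, rt
Reagents that add atoms: none
Why: Quaternisation with MeI and base-induced β-elimination of trimethylamine (Hofmann-type) from the lactone α-position should give the exocyclic C-11=C-13 methylene under conditions that spare the epoxide and both esters.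

Compound list
1 | (S)-5-(hydroxymethyl)furan-2(5H)-one | O=C1O[C@H](CO)C=C1 | starting material
2 | (S)-5-{[(tert-butyldimethylsilyl)oxy]methyl}furan-2(5H)-one | O=C1O[C@H](CO[Si](C)(C)C(C)(C)C)C=C1 | intermediate
3 | (4S,5S)-5-{[(tert-butyldimethylsilyl)oxy]methyl}-4-(1,3-dioxolan-2-yl)oxolan-2-one (trans) | C1C(=O)O[C@H](CO[Si](C)(C)C(C)(C)C)[C@H]1C1OCCO1 | intermediate
4 | (4S,5S)-4-(1,3-dioxolan-2-yl)-5-(hydroxymethyl)oxolan-2-one | C1C(=O)O[C@H](CO)[C@H]1C1OCCO1 | intermediate
5 | (2S,3S)-3-(1,3-dioxolan-2-yl)-5-oxooxolane-2-carbaldehyde | C1C(=O)O[C@H](C=O)[C@H]1C1OCCO1 | intermediate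
6 | 4-methylpent-4-en-1-ol | C=C(C)CCCO | starting material
7 | 4-methylpent-4-enal | C=C(C)CCC=O | intermediate
8 | methyl (2Z)-2-iodo-6-methylhepta-2,6-dienoate | COC(=O)/C(I)=C/CCC(C)=C | intermediate
9 | methyl (2E)-2-{(R)-[(2S,3S)-3-(1,3-dioxolan-2-yl)-5-oxooxolan-2-yl](hydroxy)methyl}-6-methylhepta-2,6-dienoate | C1C(=O)O[C@H]([C@H](O)/C(C(=O)OC)=C\CCC(C)=C)[C@H]1C1OCCO1 | intermediate
10 | methyl (2E)-2-{(R)-[(2S,3S)-3-formyl-5-oxooxolan-2-yl](hydroxy)methyl}-6-methylhepta-2,6-dienoate | C1C(=O)O[C@H]([C@H](O)/C(C(=O)OC)=C\CCC(C)=C)[C@H]1C=O | intermediate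
11 | tricyclic hydroxy lactone: methyl (4S,6R,7R,8S,9R)-4,9-epoxy-6-hydroxy-12,8-olide of the 13-norgermacr-1(10)-en-14-oate skeleton (11-oxabicyclo[4.4.1]undecene trans-fused to a saturated γ-butyrolactone) | C1C(=O)O[C@H]2[C@H]1[C@H](O)C[C@]1(C)CCC=C(C(=O)OC)[C@H]2O1 | intermediate
12 | (E)-2-methylbut-2-en-1-ol | C/C=C(\C)CO | starting material
13 | [(2R,3R)-2,3-dimethyloxiran-2-yl]methanol | OC[C@@]1(C)O[C@@H]1C | intermediate
14 | (2S,3R)-2,3-dimethyloxirane-2-carboxylic acid | OC(=O)[C@@]1(C)O[C@@H]1C | intermediate
15 | (2S,3R)-2,3-dimethyloxirane-2-carboxylic 2,4,6-trichlorobenzoic anhydride (not isolated) | O=C(OC(=O)[C@@]1(C)O[C@@H]1C)c1c(Cl)cc(Cl)cc1Cl | intermediate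
16 | C-6 (2S,3R)-2,3-dimethyloxirane-2-carboxylate of 11 (4S,6R,7R,8S,9R; CH2 at C-11) | C1C(=O)O[C@H]2[C@H]1[C@H](OC(=O)[C@@]1(C)O[C@@H]1C)C[C@]1(C)CCC=C(C(=O)OC)[C@H]2O1 | intermediate
17 | C-11 (dimethylamino)methyl derivative of 16 (C-11 epimers, both converge) | CN(C)CC1C(=O)O[C@H]2[C@H]1[C@H](OC(=O)[C@@]1(C)O[C@@H]1C)C[C@]1(C)CCC=C(C(=O)OC)[C@H]2O1 | intermediate
18 | C-11 (trimethylammonio)methyl iodide of 16 (C-11 epimers; not isolated) | C[N+](C)(C)CC1C(=O)O[C@H]2[C@H]1[C@H](OC(=O)[C@@]1(C)O[C@@H]1C)C[C@]1(C)CCC=C(C(=O)OC)[C@H]2O1.[I-] | intermediate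
19 | CNP0240298.1: methyl (4S,6R,7R,8S,9R)-6-{[(2S,3R)-2,3-dimethyloxirane-2-carbonyl]oxy}-4,9-epoxygermacra-1(10),11(13)-dien-12,8-olid-14-oate | C=C1C(=O)O[C@H]2[C@H]1[C@H](OC(=O)[C@@]1(C)O[C@@H]1C)C[C@]1(C)CCC=C(C(=O)OC)[C@H]2O1 | target

Total step count: 14. Longest linear sequence: 10 steps (steps 1–4, 7–9 and 12–14).

Steps most likely to fail

1. Step 9 (bears the label). The ten-membered C–C closure may lose to intermolecular Prins oligomerisation or to methyl transfer from aluminium to the aldehyde. It may also stop at an ene-type olefin after proton loss, or attack the aldehyde face that leads to the C-6 epimer. The fallback uses known chemistry, sets out from 5 and comes back at 11; it makes the two bonds in two operations, with an allylsilane in place of the isopropenyl group.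
   - Johnson–Claisen rearrangement of commercial 2-[(trimethylsilyl)methyl]prop-2-en-1-ol with triethyl orthoacetate (cat. propionic acid, 140 °C) would give ethyl 4-[(trimethylsilyl)methyl]pent-4-enoate F1.
   - iBu2AlH (CH2Cl2, −78 °C) would reduce it to 4-[(trimethylsilyl)methyl]pent-4-enal F2.
   - The iodo-Wittig conditions of step 6 would give methyl (2Z)-2-iodo-6-[(trimethylsilyl)methyl]hepta-2,6-dienoate F3.
   - Coupling with 5 under the conditions of step 7 would give the allylic alcohol F4, and acetal cleavage as in step 8 the hydroxy aldehyde F5.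
   - An intramolecular Hosomi–Sakurai allylation (EtAlCl2, CH2Cl2, −78 °C, high dilution), in which the allylsilane is a far stronger π-nucleophile than the alkene of 10, would close the ten-membered ring to the diol F6 with an exocyclic methylene on C-4.
   - Acid-catalysed transannular Markovnikov hydroalkoxylation (camphorsulfonic acid, CH2Cl2, rt) would then add the C-9 hydroxyl to C-4 and give 11.

2. Step 13. Deprotonation may occur at the vinylogous positions of the C-1=C-10 enoate instead of C-11, or the lactone enolate may attack the neighbouring C-6 ester carbonyl (Claisen-type acyl transfer). The fallback sets out from 16 and comes back at 19. Carboxylation with MeOMgOCO2Me (DMF, 125 °C), which is driven by magnesium chelation and is selective for the lactone α-position under equilibrating conditions, would give the α-carboxy lactone F8. Decarboxylative Mannich methylenation (aqueous formaldehyde, Et2NH, AcOH/NaOAc) would then give 19 directly.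

3. Step 7. Transmetalation of the α-iodo enoate may be slow, the α-oxygenated aldehyde may epimerise at C-8 while it waits, and facial selectivity at C-9 may be low. The fallback sets out from 9, obtained as a C-9 epimer mixture, and comes back at 9. Dess–Martin oxidation would give the alkylidene β-keto ester F7, and Corey–Bakshi–Shibata reduction ((R)-2-methyl-oxazaborolidine, catecholborane, toluene, −78 °C) would return 9 with the carbinol centre set under reagent instead of substrate control.

Further compounds
F1 | step 9 | ethyl 4-[(trimethylsilyl)methyl]pent-4-enoate | CCOC(=O)CCC(=C)C[Si](C)(C)C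
F2 | step 9 | 4-[(trimethylsilyl)methyl]pent-4-enal | O=CCCC(=C)C[Si](C)(C)C
F3 | step 9 | methyl (2Z)-2-iodo-6-[(trimethylsilyl)methyl]hepta-2,6-dienoate | COC(=O)/C(I)=C/CCC(=C)C[Si](C)(C)C
F4 | step 9 | methyl (2E)-2-{(R)-[(2S,3S)-3-(1,3-dioxolan-2-yl)-5-oxooxolan-2-yl](hydroxy)methyl}-6-[(trimethylsilyl)methyl]hepta-2,6-dienoate | C1C(=O)O[C@H]([C@H](O)/C(C(=O)OC)=C\CCC(=C)C[Si](C)(C)C)[C@H]1C1OCCO1
F5 | step 9 | methyl (2E)-2-{(R)-[(2S,3S)-3-formyl-5-oxooxolan-2-yl](hydroxy)methyl}-6-[(trimethylsilyl)methyl]hepta-2,6-dienoate | C1C(=O)O[C@H]([C@H](O)/C(C(=O)OC)=C\CCC(=C)C[Si](C)(C)C)[C@H]1C=O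
F6 | step 9 | ten-membered 6,9-diol with exocyclic methylene on C-4 (6R,7R,8S,9R; C-1=C-10 cis in the ring; saturated 12,8-lactone) | C1C(=O)O[C@H]2[C@H]1[C@H](O)CC(=C)CC/C=C(C(=O)OC)\[C@H]2O
F7 | step 7 | methyl (2E)-2-{[(2S,3S)-3-(1,3-dioxolan-2-yl)-5-oxooxolan-2-yl]carbonyl}-6-methylhepta-2,6-dienoate | C1C(=O)O[C@H](C(=O)/C(C(=O)OC)=C\CCC(C)=C)[C@H]1C1OCCO1
F8 | step 13 | C-11 carboxylic acid of 16 (C-11 epimers) | OC(=O)C1C(=O)O[C@H]2[C@H]1[C@H](OC(=O)[C@@]1(C)O[C@@H]1C)C[C@]1(C)CCC=C(C(=O)OC)[C@H]2O1
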